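**Strategy**

The dihydrofuran ring is closed last, by joining the phenolic oxygen O4' of ring B to C7. The step exploits that C7 is benzylic to ring A with the 4-methoxy group para to it, so the C7 carbinol ionizes easily, while C8 already carries ring B and C9. In one acid-mediated operation the MOM group on O4' falls off, the quinone-methide-like C7 cation forms, and O4' closes the five-membered ring trans to the C9 hydroxymethyl group, whatever the C7 configuration was. The precursor is an open-chain 1,2-diaryl-1,3-propanediol whose C8 centre comes from an Evans aldol; the cinnamyl alcohol arm is attached afterwards by Suzuki coupling.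

Key step: step 7

Remark: atoms follow neolignan numbering; ring A is the 3,4,5-trimethoxyphenyl ring on C7, ring B is the benzene ring of the benzofuran (C1'–C6', O4'), and C8 carries C9H2OH.

**Route**

Step 1
Reactants: 1 2-allyl-6-methoxyphenol
Product: 2 2-allyl-4-bromo-6-methoxyphenol
Conditions: NBS (1.0 equiv), MeCN, −20 to 0 °C, dark
Reagents that add atoms: N-bromosuccinimide, O=C1CCC(=O)N1Br
Why: Electrophilic aromatic bromination; the free OH directs to its para position because both ortho positions are substituted, and the phenol ring should react with NBS far faster than the isolated monosubstituted alkene.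

Step 2
Reactants: 2 2-allyl-4-bromo-6-methoxyphenol
Product: 3 1-allyl-5-bromo-3-methoxy-2-(methoxymethoxy)benzene
Conditions: MOMCl, iPr2NEt, CH2Cl2, 0 °C to rt
Reagents that add atoms: chloromethyl methyl ether, COCCl
Why: O-alkylation of the phenol with the α-chloro ether gives the MOM acetal, which masks O4' through the oxidative, basic and Lewis-acidic steps and is removed in the key step.

Step 3
Reactants: 3 1-allyl-5-bromo-3-methoxy-2-(methoxymethoxy)benzene
Product: 4 2-[5-bromo-3-methoxy-2-(methoxymethoxy)phenyl]acetic acid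
Conditions: KMnO4 (5 mol %), NaIO4 (4.5 equiv), K2CO3, t-BuOH–H2O, rt; cold acidification to pH 4
Reagents that add atoms: sodium periodate, [Na+].[O-]I(=O)(=O)=O; water, O
Why: Lemieux–von Rudloff oxidative cleavage: catalytic permanganate hydroxylates the terminal alkene and periodate cleaves the diol and re-oxidizes manganese, so the allyl group is shortened by one carbon to the arylacetic acid in a buffered medium that spares the MOM acetal and the aryl bromide.

Step 4
Reactants: 4 2-[5-bromo-3-methoxy-2-(methoxymethoxy)phenyl]acetic acid; 5 (R)-4-benzyl-1,3-oxazolidin-2-one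
Product: 7 (R)-4-benzyl-3-{2-[5-bromo-3-methoxy-2-(methoxymethoxy)phenyl]acetyl}-1,3-oxazolidin-2-one, via mixed pivalic anhydride 6 (not isolated)
Conditions: PivCl, Et3N, THF, −20 °C; then LiCl, 5, −20 °C to rt
Reagents that add atoms: none
Why: N-acylation of the oxazolidinone through the mixed anhydride, which is attacked at the less hindered arylacetyl carbonyl; the auxiliary stereocentre is bought in, not formed.

Step 5
Reactants: 7 (R)-4-benzyl-3-{2-[5-bromo-3-methoxy-2-(methoxymethoxy)phenyl]acetyl}-1,3-oxazolidin-2-one; 8 3,4,5-trimethoxybenzaldehyde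
Product: 10 (4R)-4-benzyl-3-{(2R,3R)-2-[5-bromo-3-methoxy-2-(methoxymethoxy)phenyl]-3-hydroxy-3-(3,4,5-trimethoxyphenyl)propanoyl}-1,3-oxazolidin-2-one, via Z-dibutylboron enolate 9 (not isolated)
Conditions: Bu2BOTf, iPr2NEt, CH2Cl2, 0 °C; then 8, −78 to 0 °C; pH 7 buffer, MeOH, 30 % H2O2
Reagents that add atoms: none
Why: Evans syn-aldol reaction: the Z-boron enolate adds through a closed Zimmerman–Traxler chair with the (R)-benzyl group blocking one enolate face, which sets C8 (2R in the imide, 8S after reduction) and C7 (3R) as the 2,3-syn pair.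

Step 6
Reactants: 10 (4R)-4-benzyl-3-{(2R,3R)-2-[5-bromo-3-methoxy-2-(methoxymethoxy)phenyl]-3-hydroxy-3-(3,4,5-trimethoxyphenyl)propanoyl}-1,3-oxazolidin-2-one
Product: 11 (1R,2S)-2-[5-bromo-3-methoxy-2-(methoxymethoxy)phenyl]-1-(3,4,5-trimethoxyphenyl)propane-1,3-diol
Conditions: LiBH4, MeOH (1 equiv), THF, 0 °C
Reagents that add atoms: none
Why: Reductive cleavage of the N-acyl oxazolidinone at the exocyclic carbonyl gives the C9 alcohol and releases the auxiliary without touching C8–H, so C8 keeps its geometry (the descriptor changes from R to S only through the CIP priorities).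

Step 7
Reactants: 11 (1R,2S)-2-[5-bromo-3-methoxy-2-(methoxymethoxy)phenyl]-1-(3,4,5-trimethoxyphenyl)propane-1,3-diol
Product: 14 [(2R,3S)-5-bromo-7-methoxy-2-(3,4,5-trimethoxyphenyl)-2,3-dihydro-1-benzofuran-3-yl]methanol, via phenol triol 12 (not isolated), via C7 benzylic cation 13 (not isolated)
Conditions: 6 M aq. HCl–THF (1:4), 0 to 35 °C, 0.02 M
Reagents that add atoms: none
Why: Aqueous acid hydrolyses the aryl MOM acetal to free O4' (triol 12) and ionizes the C7 carbinol to cation 13, which ring A stabilizes through its para 4-methoxy group (an O-methylated quinone methide); O4' then captures C7. The closest known reaction type is the acid-mediated cyclodehydration of 1-aryl-2-(2-hydroxyaryl)propane-1,3-diols to trans-2-aryl-2,3-dihydrobenzofurans, the ring-closing event of 8–5' neolignan formation. The dihydrofuran ring closes in a 5-exo-tet-type SN1 mode, O4' attacking C7 while water leaves from outside the ring. C7 is the new stereocentre and is controlled by C8: the aryl group should settle trans to the C9 hydroxymethyl group in the envelope transition state, and reversibility of the closure should funnel any cis ether to the trans ether, so both C7 epimers converge on (7R,8S). The step needs O4' to win over O9 (five- against four-membered ring) and C8 to stay intact, which the tether O4'–C4'–C3'–C8–C7 and the absence of an acidifying group on C8 (C9 is already an alcohol) should secure at low temperature and high dilution.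

Step 8
Reactants: 14 [(2R,3S)-5-bromo-7-methoxy-2-(3,4,5-trimethoxyphenyl)-2,3-dihydro-1-benzofuran-3-yl]methanol; 15 (E)-3-(4,4,5,5-tetramethyl-1,3,2-dioxaborolan-2-yl)prop-2-en-1-ol
Product: 16 (-)-(7R,8S,7'E)-3,4,5,5'-tetramethoxy-4',7-epoxy-8,3'-neolign-7'-ene-9,9'-diol
Conditions: Pd(dppf)Cl2 (5 mol %), K3PO4, 1,4-dioxane–H2O, 80 °C
Reagents that add atoms: none
Why: Suzuki–Miyaura coupling: oxidative addition of the aryl bromide to zerovalent palladium, transmetalation of the (E)-alkenylboronate and reductive elimination proceed with retention of the alkene geometry, and the free hydroxyls and the benzylic ether should be inert to the mild aqueous base.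

**Compound list**

1 | 2-allyl-6-methoxyphenol | C=CCc1cccc(OC)c1O | starting material
2 | 2-allyl-4-bromo-6-methoxyphenol | C=CCc1cc(Br)cc(OC)c1O | intermediate
3 | 1-allyl-5-bromo-3-methoxy-2-(methoxymethoxy)benzene | C=CCc1cc(Br)cc(OC)c1OCOC | intermediate
4 | 2-[5-bromo-3-methoxy-2-(methoxymethoxy)phenyl]acetic acid | OC(=O)Cc1cc(Br)cc(OC)c1OCOC | intermediate
5 | (R)-4-benzyl-1,3-oxazolidin-2-one | O=C1N[C@H](Cc2ccccc2)CO1 | starting material
6 | mixed anhydride of 4 with pivalic acid | CC(C)(C)C(=O)OC(=O)Cc1cc(Br)cc(OC)c1OCOC | intermediate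
7 | (R)-4-benzyl-3-{2-[5-bromo-3-methoxy-2-(methoxymethoxy)phenyl]acetyl}-1,3-oxazolidin-2-one | O=C(Cc1cc(Br)cc(OC)c1OCOC)N1[C@H](Cc2ccccc2)COC1=O | intermediate
8 | 3,4,5-trimethoxybenzaldehyde | COc1cc(C=O)cc(OC)c1OC | starting material
9 | Z-dibutylboron enolate of 7 | CCCCB(CCCC)O/C(=C\c1cc(Br)cc(OC)c1OCOC)N1[C@H](Cc2ccccc2)COC1=O | intermediate
10 | (4R)-4-benzyl-3-{(2R,3R)-2-[5-bromo-3-methoxy-2-(methoxymethoxy)phenyl]-3-hydroxy-3-(3,4,5-trimethoxyphenyl)propanoyl}-1,3-oxazolidin-2-one | O=C([C@H](c1cc(Br)cc(OC)c1OCOC)[C@@H](O)c1cc(OC)c(OC)c(OC)c1)N1[C@H](Cc2ccccc2)COC1=O | intermediate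
11 | (1R,2S)-2-[5-bromo-3-methoxy-2-(methoxymethoxy)phenyl]-1-(3,4,5-trimethoxyphenyl)propane-1,3-diol | OC[C@H](c1cc(Br)cc(OC)c1OCOC)[C@@H](O)c1cc(OC)c(OC)c(OC)c1 | intermediate
12 | (1R,2S)-2-(5-bromo-2-hydroxy-3-methoxyphenyl)-1-(3,4,5-trimethoxyphenyl)propane-1,3-diol | OC[C@H](c1cc(Br)cc(OC)c1O)[C@@H](O)c1cc(OC)c(OC)c(OC)c1 | intermediate
13 | C7 benzylic cation of 12 (C8 geometry unchanged) | OC[C@H](c1cc(Br)cc(OC)c1O)[CH+]c1cc(OC)c(OC)c(OC)c1 | intermediate
14 | [(2R,3S)-5-bromo-7-methoxy-2-(3,4,5-trimethoxyphenyl)-2,3-dihydro-1-benzofuran-3-yl]methanol | COc1cc([C@@H]2Oc3c(OC)cc(Br)cc3[C@H]2CO)cc(OC)c1OC | intermediate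
15 | (E)-3-(4,4,5,5-tetramethyl-1,3,2-dioxaborolan-2-yl)prop-2-en-1-ol | OC/C=C/B1OC(C)(C)C(C)(C)O1 | starting material
16 | (-)-(7R,8S,7'E)-3,4,5,5'-tetramethoxy-4',7-epoxy-8,3'-neolign-7'-ene-9,9'-diol | COc1cc([C@@H]2Oc3c(OC)cc(/C=C/CO)cc3[C@H]2CO)cc(OC)c1OC | target

**Step count and risks**

Total step count: 8. Longest linear sequence: 8 steps (1 to 16); compounds 5, 8 and 15 are bought.

Steps most likely to fail:

1. Step 7 (key step). The aqueous acid needed to cleave the aryl MOM ether may let the C7 cation lose H8 to give the 2,3-diarylallyl alcohol. Re-protonation of that alkene, or re-ionization of the product, would erode the configuration at C8 and the trans selectivity. The fallback closes the ring one step earlier, setting out from aldol adduct 10. Anhydrous BF3·OEt2 with Me2S in CH2Cl2 at −40 °C should remove the MOM group and ionize C7 with the auxiliary still on C9, giving (4R)-4-benzyl-3-{[(2R,3R)-5-bromo-7-methoxy-2-(3,4,5-trimethoxyphenyl)-2,3-dihydro-1-benzofuran-3-yl]carbonyl}-1,3-oxazolidin-2-one F1. At this oxidation level, loss of H8 gives a conjugated acryloyl imide that should not re-enter the cation manifold, so cyclized material keeps C8. Reduction of F1 with LiBH4 (THF, 0 °C) then returns to the route at compound 14.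

2. Step 3. Permanganate may over-oxidize the enolizable arylacetaldehyde formed on the way, degrading it by a further carbon, or may attack the electron-rich ring. The fallback sets out from compound 3 and intercepts the aldehyde. Lemieux–Johnson cleavage (OsO4 cat., NaIO4, 2,6-lutidine, dioxane–H2O) should stop at 2-[5-bromo-3-methoxy-2-(methoxymethoxy)phenyl]acetaldehyde F2. Chlorite (NaClO2, NaH2PO4, 2-methyl-2-butene, t-BuOH–H2O), which cannot cleave the enol, then oxidizes F2, returning to the route at compound 4.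

3. Step 5. The boron enolate of the ortho,ortho'-disubstituted arylacetyl imide may add slowly to the electron-rich aldehyde, with poor facial control, retro-aldol on work-up or partial MOM loss to Bu2BOTf. The fallback sets out from acid 4 and changes auxiliary and enolate metal. Coupling with (R)-4-benzyl-1,3-thiazolidine-2-thione (EDC·HCl, DMAP, CH2Cl2) gives (R)-4-benzyl-3-{2-[5-bromo-3-methoxy-2-(methoxymethoxy)phenyl]acetyl}-1,3-thiazolidine-2-thione F3. Its chlorotitanium enolate (TiCl4, iPr2NEt, N-methyl-2-pyrrolidinone, CH2Cl2, −78 °C) should add to aldehyde 8 in the Evans-syn sense to give (4R)-4-benzyl-3-{(2R,3R)-2-[5-bromo-3-methoxy-2-(methoxymethoxy)phenyl]-3-hydroxy-3-(3,4,5-trimethoxyphenyl)propanoyl}-1,3-thiazolidine-2-thione F4. Reductive cleavage of F4 with NaBH4 (THF–EtOH, 0 °C) returns to the route at compound 11.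

Further compounds

F1 | step 7 | (4R)-4-benzyl-3-{[(2R,3R)-5-bromo-7-methoxy-2-(3,4,5-trimethoxyphenyl)-2,3-dihydro-1-benzofuran-3-yl]carbonyl}-1,3-oxazolidin-2-one | COc1cc([C@@H]2Oc3c(OC)cc(Br)cc3[C@H]2C(=O)N2[C@H](Cc4ccccc4)COC2=O)cc(OC)c1OC
F2 | step 3 | 2-[5-bromo-3-methoxy-2-(methoxymethoxy)phenyl]acetaldehyde | O=CCc1cc(Br)cc(OC)c1OCOC
F3 | step 5 | (R)-4-benzyl-3-{2-[5-bromo-3-methoxy-2-(methoxymethoxy)phenyl]acetyl}-1,3-thiazolidine-2-thione | O=C(Cc1cc(Br)cc(OC)c1OCOC)N1[C@H](Cc2ccccc2)CSC1=S
F4 | step 5 | (4R)-4-benzyl-3-{(2R,3R)-2-[5-bromo-3-methoxy-2-(methoxymethoxy)phenyl]-3-hydroxy-3-(3,4,5-trimethoxyphenyl)propanoyl}-1,3-thiazolidine-2-thione | O=C([C@H](c1cc(Br)cc(OC)c1OCOC)[C@@H](O)c1cc(OC)c(OC)c(OC)c1)N1[C@H](Cc2ccccc2)CSC1=S
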